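(The numbers in the tables are calculated for an exercise, and the scatter is random.)

The closed, stirred vessel holds the racemic substrate, L and Z, with single-handed reagent J, which turns L into G. We read G as a percentage of L and Z together.

all flasks: L 0.50 mM; Z 0.50 mM

| flask | J | temperature | remark | time |
|---|---|---|---|---|
| west | 2 mM | 35 °C | the very flask that is asked about, followed so far |  |
| north-east | 2 mM | 20 °C | run made earlier |  |
| flask | 2.00 mM | 35 °C |  | 1.0 h |

- west (time / min: G / %): 4.00: 37.0; 8.00: 37.7; 15.0: 38.0; 25.0: 37.7; 50.0: 37.0
- north-east (time / min: G / %): 8.00: 45.5; 15.0: 45.5; 30.0: 44.4; 50.0: 45.2; 120: 44.5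

(each reading ± 0.5 percentage points)

- J is single-handed; L and Z are mirror images of each other, charged as a racemate, each of them at the stated concentration
- G that was removed still counts
- additions bring no volume worth counting
- the handed part of J does not stay in what it makes, so the products of the two hands are mirror images too

- violet: at 1.0 h raise the temperature by 20 K, then wait 20 min
- grey: at 1.0 h add J, 100% of the amount charged, then wait 20 min
- blue: at 1.0 h take out 90% of the G then present, then wait 20 min
- ochre: change nothing and wait 20 min more

1. G, in percent of the L and Z together first charged, at 1.0 h
2. the remedy with the largest gain of G, or "none" below 2 percentage points (violet / grey / blue / ochre / none)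
3. G present, with what was taken out counted in, in percent of the L and Z together first charged, after violet
4. G present, with what was taken out counted in, in percent of the L and Z together first charged, after grey

In the west run, G is flat from the first reading at 4.00 min to the last, with a mean of 37.5%. That is 0.375 mM of G from 2.00 mM of J. A flat line fits either an equilibrium or a stop, and the west readings do not choose between them.

Our reckoning takes a stop, with J as the limiting reagent. J stands at 4.00 equivalents to L, yet it gave less G than its charge, so we suppose that J is also lost elsewhere. Two amounts then matter: the J charged and its reach, the charge that lowers the share not turned into G by one e-fold, 4.26 mM. We assume that L and Z interconvert, so that Z can also reach G, and that the share falls exponentially with J.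

In the west flask their ratio is 0.469. Grey brings the J charged to 4.00 mM in total, counting the first portion, so we reckon 60.9% G, a gain of 23 percentage points. If the flask has stopped, heating, removing G or waiting should leave G at 37.5%, so our choice is grey.

The forecast gives 37.5% now, 23% after violet, 43.5% after grey and blue as best, on its ground that “A lower plateau when hotter points to an exothermic equilibrium rather than a kinetic stop”. We part from it on the remedies.

The flask gives 37.6% now, 37.6% after violet, 57.4% after grey and grey as best.

    L ⇌ Z (k = 0.0250 s⁻¹, Ea = 83.0 kJ mol⁻¹)
    J + Z → X (k = 9.00 M⁻¹ s⁻¹, Ea = 48.0 kJ mol⁻¹)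
    J → Q (k = 0.0200 s⁻¹, Ea = 83.0 kJ mol⁻¹)
    J + L → G (k = 27.0 M⁻¹ s⁻¹, Ea = 43.0 kJ mol⁻¹)
    2 J → E (k = 8.60 M⁻¹ s⁻¹, Ea = 44.0 kJ mol⁻¹)
    (constants at 35 °C)

At 60.0 min the flask holds J at 0% of its charge. Our grey figure stands 3.5 points above the result. The neighbouring flask is the same flask with 0.80 mM of J, a ratio to the reach of 0.188, so the same reckoning gives 17.1% G. That neighbouring flask gives 21.3%.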